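**Plan**
- Retrosynthesis: the six O‑methyl ethers and two auxiliary C4 bromines go last. Each benzofuranone is then cut at O1–C7a and C3–C3a (four bonds in all), giving two molecules of 3‑bromo‑5‑methoxybenzyne and one dimethyl 2,5‑dihydroxy‑3,4‑diarylmuconate. That diester is cut at its central C3–C4 bond (C10–C10' of the target) into two arylpyruvate esters.
- Enabling feature: ring A is fused to each furanone through the neighbouring bonds O1–C7a and C3–C3a. One aryne can accept this ortho pair from an enolate oxygen and from the ester carbonyl carbon geminal to it (O1–C2–C3 of the future ring).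
- Forward: veratraldehyde → azlactone → arylpyruvate ester; iodine‑mediated enolate dimerisation joins the chain; the twofold aryne annulation closes both furanone rings in one flask; debromination and O‑demethylation finish.
- Stereochemistry: there are no stereocentres. The two tetrasubstituted (Z) alkenes are carried over from the (2Z,4Z)‑dienediolate and are push–pull double bonds under thermodynamic control.

Key step: step 7

Assumption: the natural (Z,Z) geometry (each catechol ring beside the C3 carbonyl, the other furanone arm beside the smaller ring oxygen O1) is taken to be the thermodynamically preferred one, so equilibration of the push–pull alkenes converges on it.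
Assumption: the arylpyruvate dimer is drawn and named as its conjugated bis‑enol; any keto tautomer present gives the same dienediolate on deprotonation.

**Step 1**
Reactants: 1 3,4‑dimethoxybenzaldehyde (veratraldehyde); 2 N‑acetylglycine
Product: 4 (Z)‑4‑(3,4‑dimethoxybenzylidene)‑2‑methyloxazol‑5(4H)‑one, via 2‑methyloxazol‑5(4H)‑one 3 (not isolated)
Conditions: Ac2O, NaOAc, 110 °C
Reagents that add atoms: none
Why: Erlenmeyer–Plöchl azlactone synthesis, in which acetic anhydride cyclodehydrates N‑acetylglycine to oxazolone 3 and its acidic C4 methylene condenses with the aldehyde (Perkin‑type aldol/dehydration) to give the thermodynamically preferred (Z)‑azlactone.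

**Step 2**
Reactants: 4 (Z)‑4‑(3,4‑dimethoxybenzylidene)‑2‑methyloxazol‑5(4H)‑one
Product: 6 3‑(3,4‑dimethoxyphenyl)‑2‑oxopropanoic acid, via acetamidoacrylic acid 5 (not isolated)
Conditions: 3 M HCl, reflux
Reagents that add atoms: water, O
Why: Acidic azlactone hydrolysis opens the lactone to dehydroamino acid 5 and then hydrolyses the enamide through its imine tautomer to the α‑keto acid, the classical arylpyruvic acid preparation; aryl methyl ethers are inert to dilute HCl.

**Step 3**
Reactants: 6 3‑(3,4‑dimethoxyphenyl)‑2‑oxopropanoic acid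
Product: 7 methyl 3‑(3,4‑dimethoxyphenyl)‑2‑oxopropanoate
Conditions: MeI, KHCO3, DMF, rt
Reagents that add atoms: iodomethane, CI
Why: SN2 O‑alkylation of the carboxylate under bicarbonate, a base too weak to engage the enolisable C3 position appreciably, should give the methyl ester without the ketalisation or self‑aldolisation that acidic esterification of arylpyruvic acids invites.

**Step 4**
Reactants: 7 methyl 3‑(3,4‑dimethoxyphenyl)‑2‑oxopropanoate (2 equiv)
Product: 10 dimethyl (2Z,4Z)‑3,4‑bis(3,4‑dimethoxyphenyl)‑2,5‑dihydroxyhexa‑2,4‑dienedioate, via sodium enolate 8 (not isolated), via diketone 9 (not isolated)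
Conditions: NaH, THF, 0 °C; I2 (0.5 equiv), −78 °C → rt; aq. Na2S2O3 / dilute HCl work‑up
Reagents that add atoms: none
Why: Oxidative homocoupling of an enolate with iodine (α‑iodination of one enolate, C‑alkylation by a second), a known way of joining two arylpyruvate units at C3, gives 1,4‑diketone 9, which tautomerises to the conjugated, hydrogen‑bonded bis‑enol so that its two stereocentres are erased.

**Step 5**
Reactants: 11 2,6‑dibromo‑4‑methoxyphenol
Product: 12 (2,6‑dibromo‑4‑methoxyphenoxy)trimethylsilane
Conditions: HN(SiMe3)2, THF, 70 °C; evaporate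
Reagents that add atoms: hexamethyldisilazane, C[Si](C)(C)N[Si](C)(C)C
Why: O‑silylation of a phenol with hexamethyldisilazane proceeds cleanly with ammonia as the only by‑product and leaves a crude silyl ether suitable for direct lithiation.

**Step 6**
Reactants: 12 (2,6‑dibromo‑4‑methoxyphenoxy)trimethylsilane
Product: 15 2‑bromo‑4‑methoxy‑6‑(trimethylsilyl)phenyl trifluoromethanesulfonate, via aryllithium 13 (not isolated), via lithium phenoxide 14 (not isolated)
Conditions: n‑BuLi, THF, −78 °C; then Tf2O, −78 °C → rt
Reagents that add atoms: trifluoromethanesulfonic anhydride, O=S(=O)(OS(=O)(=O)C(F)(F)F)C(F)(F)F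
Why: Bromine–lithium exchange at one of the two equivalent C–Br bonds, anionic 1,3 O→C silyl migration (retro‑Brook rearrangement) and O‑triflation of the resulting phenoxide is the standard entry to ortho‑silylaryl triflates that keep a halogen next to the triflate.

**Step 7**
Reactants: 10 dimethyl (2Z,4Z)‑3,4‑bis(3,4‑dimethoxyphenyl)‑2,5‑dihydroxyhexa‑2,4‑dienedioate; 15 2‑bromo‑4‑methoxy‑6‑(trimethylsilyl)phenyl trifluoromethanesulfonate (3 equiv, added slowly)
Product: 19 (2Z,2'Z)‑2,2'‑[1,2‑bis(3,4‑dimethoxyphenyl)ethane‑1,2‑diylidene]bis(4‑bromo‑6‑methoxy‑1‑benzofuran‑3(2H)‑one), via dipotassium dienediolate 16 (not isolated), via 3‑bromo‑5‑methoxybenzyne 17 (not isolated), via mono‑annulated enolate 18 (not isolated)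
Conditions: KH (2.1 equiv), 18‑crown‑6, THF, 0 °C; then 15, KF, 18‑crown‑6, THF, 0 °C → rt, Ar; H2O work‑up
Reagents that add atoms: none
Why: Proposed new method: fluoride unmasks aryne 17 from 15, each enolate oxygen of dienediolate 16 adds at the aryne carbon remote from bromine, and the aryl anion formed next to bromine attacks the geminal methyl ester and expels methoxide, giving first enolate 18 and then, by the same sequence on the other half, 19, so that two O1–C7a and two C3–C3a bonds form in one flask. The closest known reaction type is the aryne annulation of salicylate esters to xanthones (O‑addition to the aryne followed by intramolecular acyl substitution), transposed here from a phenoxide to an α‑keto ester enolate. Each furanone ring closes by 5‑exo‑trig attack of the aryl anion on the ester carbonyl. No stereocentre is created; the (Z,Z) alkene geometry is inherited from the dienediolate and, each new alkene being a push–pull enol ether/enone, can relax to the thermodynamic arrangement. The step needs O‑ rather than C‑arylation, which the fully substituted, shielded enolate carbon and the crown‑separated potassium enolate should favour, and it needs acyl capture to outrun protonation of the aryl anion, which prior deprotonation with KH secures by leaving no proton source in the aprotic medium. The regiochemistry of aryne capture (O1 meta and C3 para to the methoxy group) is secured by the bromine atom, which distorts the aryne and stabilises the anion developing at the adjacent carbon.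

**Step 8**
Reactants: 19 4,4'‑dibromo‑hexa‑O‑methyl derivative of the target
Product: 20 (2Z,2'Z)‑2,2'‑[1,2‑bis(3,4‑dimethoxyphenyl)ethane‑1,2‑diylidene]bis(6‑methoxy‑1‑benzofuran‑3(2H)‑one)
Conditions: Pd(PPh3)4 (cat.), HCO2Na, DMF, 90 °C
Reagents that add atoms: none
Why: Palladium‑catalysed hydrodehalogenation (oxidative addition of zerovalent palladium into the carbonyl‑activated aryl C–Br bonds, formate exchange, decarboxylation to a palladium hydride, C–H reductive elimination) should remove both bromines while aryl ethers, ketones and the hindered tetrasubstituted alkenes stay untouched.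

**Step 9**
Reactants: 20 hexa‑O‑methyl derivative of the target
Product: 21 (2Z,2'Z)‑2,2'‑[1,2‑bis(3,4‑dihydroxyphenyl)ethane‑1,2‑diylidene]bis(6‑hydroxy‑1‑benzofuran‑3(2H)‑one)
Conditions: BBr3 (excess), CH2Cl2, −78 °C → rt; then ice/H2O
Reagents that add atoms: none
Why: Lewis acid‑mediated cleavage of aryl methyl ethers with BBr3 (bromide attack on the methyl group of each borane–ether complex, hydrolysis of the aryl borates on work‑up) is the established way to unmask polymethoxy aurones, and the acidic medium lets the push–pull alkenes settle in the assumed thermodynamic (Z,Z) geometry.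

**Compound list**
1 | 3,4‑dimethoxybenzaldehyde (veratraldehyde) | COc1ccc(C=O)cc1OC | starting material
2 | N‑acetylglycine | CC(=O)NCC(=O)O | starting material
3 | 2‑methyloxazol‑5(4H)‑one | CC1=NCC(=O)O1 | intermediate
4 | (Z)‑4‑(3,4‑dimethoxybenzylidene)‑2‑methyloxazol‑5(4H)‑one | CC1=N/C(=C\c2ccc(OC)c(OC)c2)C(=O)O1 | intermediate
5 | (Z)‑2‑acetamido‑3‑(3,4‑dimethoxyphenyl)acrylic acid | CC(=O)N/C(=C\c1ccc(OC)c(OC)c1)C(=O)O | intermediate
6 | 3‑(3,4‑dimethoxyphenyl)‑2‑oxopropanoic acid | COc1ccc(CC(=O)C(=O)O)cc1OC | intermediate
7 | methyl 3‑(3,4‑dimethoxyphenyl)‑2‑oxopropanoate | COC(=O)C(=O)Cc1ccc(OC)c(OC)c1 | intermediate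
8 | sodium (Z)‑enolate of 7 | COC(=O)/C([O-])=C/c1ccc(OC)c(OC)c1.[Na+] | intermediate
9 | dimethyl 3,4‑bis(3,4‑dimethoxyphenyl)‑2,5‑dioxohexanedioate (mixture of diastereomers) | COC(=O)C(=O)C(c1ccc(OC)c(OC)c1)C(c1ccc(OC)c(OC)c1)C(=O)C(=O)OC | intermediate
10 | dimethyl (2Z,4Z)‑3,4‑bis(3,4‑dimethoxyphenyl)‑2,5‑dihydroxyhexa‑2,4‑dienedioate | COC(=O)/C(=C(/C(=C(\O)C(=O)OC)c1ccc(OC)c(OC)c1)c1ccc(OC)c(OC)c1)O | intermediate
11 | 2,6‑dibromo‑4‑methoxyphenol | COc1cc(Br)c(O)c(Br)c1 | starting material
12 | (2,6‑dibromo‑4‑methoxyphenoxy)trimethylsilane | COc1cc(Br)c(O[Si](C)(C)C)c(Br)c1 | intermediate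
13 | (2‑bromo‑6‑lithio‑4‑methoxyphenoxy)trimethylsilane | COc1cc(Br)c(O[Si](C)(C)C)c([Li])c1 | intermediate
14 | lithium 2‑bromo‑4‑methoxy‑6‑(trimethylsilyl)phenoxide | COc1cc(Br)c([O-])c([Si](C)(C)C)c1.[Li+] | intermediate
15 | 2‑bromo‑4‑methoxy‑6‑(trimethylsilyl)phenyl trifluoromethanesulfonate | COc1cc(Br)c(OS(=O)(=O)C(F)(F)F)c([Si](C)(C)C)c1 | intermediate
16 | dipotassium (2Z,4Z)‑dienediolate of 10 | COC(=O)/C(=C(/C(=C(\[O-])C(=O)OC)c1ccc(OC)c(OC)c1)c1ccc(OC)c(OC)c1)[O-].[K+].[K+] | intermediate
17 | 3‑bromo‑5‑methoxybenzyne | COC1=CC#CC(Br)=C1 | intermediate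
18 | potassium enolate of the mono‑annulated product (one 4‑bromo‑6‑methoxybenzofuranone, one remaining α‑keto ester enolate) | O=C1/C(=C(/C(=C(\[O-])C(=O)OC)c2ccc(OC)c(OC)c2)c2ccc(OC)c(OC)c2)Oc2cc(OC)cc(Br)c21.[K+] | intermediate
19 | 4,4'‑dibromo‑hexa‑O‑methyl derivative of the target | O=C1/C(=C(/C(=C2\Oc3cc(OC)cc(Br)c3C2=O)c2ccc(OC)c(OC)c2)c2ccc(OC)c(OC)c2)Oc2cc(OC)cc(Br)c21 | intermediate
20 | hexa‑O‑methyl derivative of the target | O=C1/C(=C(/C(=C2\Oc3cc(OC)ccc3C2=O)c2ccc(OC)c(OC)c2)c2ccc(OC)c(OC)c2)Oc2cc(OC)ccc21 | intermediate
21 | (2Z,2'Z)‑2,2'‑[1,2‑bis(3,4‑dihydroxyphenyl)ethane‑1,2‑diylidene]bis(6‑hydroxy‑1‑benzofuran‑3(2H)‑one) | O=C1/C(=C(/C(=C2\Oc3cc(O)ccc3C2=O)c2ccc(O)c(O)c2)c2ccc(O)c(O)c2)Oc2cc(O)ccc21 | target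

Total step count: 9. Longest linear sequence: 7 steps (steps 1, 2, 3, 4, 7, 8, 9); steps 5 and 6 form the two‑step side branch to the aryne precursor.

**Steps most likely to fail**

1. Step 7. The ambident enolate may arylate at carbon and go on to C–C insertion. The ortho‑bromoaryl anion may lose bromide to a second aryne before it reaches the ester. Liberated methoxide may consume aryne, or the sequence may stop after one annulation. The fallback uses only known reactions, builds the furanones before the central bond, sets out from 1 and rejoins the route at 20. Veratraldehyde 1 is condensed with purchased 6‑methoxybenzofuran‑3(2H)‑one F1 (KOH/MeOH or neutral alumina, the standard aldol route to aurones) to give (Z)‑2‑(3,4‑dimethoxybenzylidene)‑6‑methoxybenzofuran‑3(2H)‑one F2. Bromine addition across the exocyclic alkene (pyridinium tribromide, CH2Cl2, 0 °C) gives 2‑bromo‑2‑[bromo(3,4‑dimethoxyphenyl)methyl]‑6‑methoxybenzofuran‑3(2H)‑one F3. Dehydrobromination with Et3N, which can only remove the C10 hydrogen, gives (Z)‑2‑[bromo(3,4‑dimethoxyphenyl)methylidene]‑6‑methoxybenzofuran‑3(2H)‑one F4. Reductive homocoupling of this alkenyl bromide with Ni(cod)2/PPh3 in DMF (zerovalent nickel, Semmelhack‑type coupling with retention of alkene geometry) joins C10 to C10' and delivers 20 directly. This bypasses both the aryne chemistry and the debromination.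

2. Step 4. Iodine may over‑oxidise the product enolate to the ene‑dione, the enolates may couple through oxygen, or the diketone may enolise incompletely. The fallback separates the electrophilic and nucleophilic roles, sets out from 7 and returns at 10. Half of ester 7 is brominated at C3 through its enol (Br2, CH2Cl2, 0 °C) to give methyl 3‑bromo‑3‑(3,4‑dimethoxyphenyl)‑2‑oxopropanoate F5. This benzylic bromide is then C‑alkylated (SN2) by preformed sodium enolate 8 (NaH, THF, −78 °C → rt) with no free oxidant present, giving diketone 9, which enolises to 10.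

3. Step 8. Palladium hydride may reduce the push–pull alkenes in conjugate fashion, or oxidative addition may stall at the hindered C–Br bonds peri to the C3 carbonyls. The fallback changes the mechanism from two‑electron palladium hydride chemistry to a radical chain. It sets out from 19 and returns at 20: tris(trimethylsilyl)silane and AIBN in toluene at 90 °C abstract bromine, and the aryl radicals are quenched by hydrogen‑atom transfer. The only cyclisation open to them is a disfavoured 5‑endo attack on the exocyclic alkene. No new compound is made.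

**Further compounds**
F1 | step 7 | 6‑methoxybenzofuran‑3(2H)‑one (purchased) | COc1ccc2c(c1)OCC2=O
F2 | step 7 | (Z)‑2‑(3,4‑dimethoxybenzylidene)‑6‑methoxybenzofuran‑3(2H)‑one | COc1ccc2c(c1)O/C(=C\c1ccc(OC)c(OC)c1)C2=O
F3 | step 7 | 2‑bromo‑2‑[bromo(3,4‑dimethoxyphenyl)methyl]‑6‑methoxybenzofuran‑3(2H)‑one | COc1ccc2c(c1)OC(Br)(C(Br)c1ccc(OC)c(OC)c1)C2=O
F4 | step 7 | (Z)‑2‑[bromo(3,4‑dimethoxyphenyl)methylidene]‑6‑methoxybenzofuran‑3(2H)‑one | COc1ccc2c(c1)O/C(=C(\Br)c1ccc(OC)c(OC)c1)C2=O
F5 | step 4 | methyl 3‑bromo‑3‑(3,4‑dimethoxyphenyl)‑2‑oxopropanoate | COC(=O)C(=O)C(Br)c1ccc(OC)c(OC)c1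
F0 | step 8 | none | none
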